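We reckon this flask by one ratio: what the dissolution could deliver by the time of reading into a solution kept empty, divided by the charge. We call it the supply ratio, a Damköhler number of the dissolution. Solid X dissolves to J at a rate proportional to the undersaturation, and J splits reversibly into D and Z.

X 1.0 M; time 12 min

1. how much D there is at 12 min, in percent of the X charged
2. concentration of J in solution at 12 min, in percent of saturation

With 0.00417 s⁻¹ and 0.62 M, the supply ratio at 12 min is 186 %, so the solid seems bound to run out. But that ceiling assumes J stays at nothing. If the charge does dissolve and step two reaches equilibrium, D and Z equal 0.596 M and J is 0.404 M, which is 65.2 % of saturation, so at that end J stands lower than the solubility.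

We treat J as a correction to the supply. If J stood at that final level throughout, the supply ratio would shrink to 64.8 %, less than the whole charge. That estimate is too harsh, though: J starts from nothing. Taking its mean as half of the final level gives 125 %, more than the charge, and by this rough estimate the charge has dissolved near 9.56 min.

A doubt remains: does step two catch up in the time left? Its relaxation half-life at equilibrium is 0.386 min, shorter than the remaining 2.44 min. So we commit to D at 59.6 % of the charge.

The forecast gives 59.5 % and 65.3 %, on the ground that “the J + D total reaches the 1.0 M charge before saturation is approached”. The simulation gives 59.5 % and 65.3 %.

    X ⇌ J, rate k1*(cs1 - [J]) while solid is left; crystals form when [J] > cs1 (cs1 = 0.62 M, k1 = 0.00417 s⁻¹)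
    J ⇌ D + Z (K2 = 0.879 M, k2 = 0.0127 s⁻¹)

Against a supply ratio of 186 %, the net dissolution in this flask up to 12 min came to 100 % of the X charged, leaving X at 0 %. The relaxation half-life of step two at that time is 0.386 min, short against the run, and D stands at 59.5 % of the charge, against 59.6 % after 120 min.

Read at 3.0 min, the same flask has a supply ratio of 46.5 %, below the charge, so solid must remain and at most that share has dissolved. The simulation shows X at 61.7 % of the charge, hence 38.3 % dissolved, with D at 21.7 % of the charge.

All constants stand for no real mixture; the result is computed.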